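## The problem

The target **17** is a 2,3,4-trisubstituted oxolane of the lariciresinol type: C2 carries a 3,4-dihydroxyphenyl group, C3 an acetoxymethyl group and C4 a 4-hydroxy-3-methoxybenzyl group. The configuration is (2S,3R,4R), so the aryl group is trans to the acetoxymethyl group and the acetoxymethyl group is cis to the arylmethyl group. The three stereocentres are contiguous, so one centre set in absolute terms can control the others: C3 can be tied cis to C4 through a fused ring, and C2, a benzylic ether carbon, prefers to lie trans to C3. The two aryl groups differ and must be brought in separately. Three features will not bear rough treatment: the free catechol (air, base), the single aliphatic acetate beside three phenols, and the C2–O1 bond, which is benzylic and open to acid ionisation and hydrogenolysis. The key step rests on the ring itself: O1–C5–C4 is an O–CH2–CH unit whose C4 substituent begins with one carbon, and C2–C3 is an aryl-CH–C unit whose C3 substituent is one oxygenated carbon. With a vinyl group standing for the first substituent and an ester for the second, the ring is the formal (3+2) adduct of 2-vinyloxirane **4** and arylidene malonate **3**, joined at O1–C2 and C3–C4.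

## Retrosynthesis

**17 from 16.** The three phenols are traced back to benzyl ethers and the side-chain methylene to a benzylic acetoxy carbon. In the forward sense one hydrogenolysis cuts the three benzyl–oxygen bonds and the benzylic C–OAc bond. The neighbouring option, freeing the phenols earlier and then acetylating the primary alcohol among them, would need a selective aryl deacetylation and would carry the catechol through several steps. Here the acetate is placed while no phenol is free, and the catechol appears only in the last step. The forward reaction must leave the ring C2–O1 bond intact.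

**16 from 15 from 14.** Two acyl–oxygen bonds are removed to give diol **15**, and the diol is folded back into the cis-fused γ-lactone **14**. The lactone holds the C3 carbon at the acid oxidation level and, through the ring fusion, cis to the C4 side chain, which is the 3,4-relation the target needs. The forward steps are a hydride reduction and a double acetylation; neither touches a stereocentre.

**14 from 12.** A methoxycarbonyl group is put back on C3. Precursor **12** has no stereochemical problem at C3 beyond the ring fusion, because only the cis-fused bicycle can exist. The forward dealkoxycarbonylation must protonate the lactone enolate without opening either ring.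

**12 from 7 and 10.** The aryl–carbon bond of the side chain and the lactone O–acyl bond are cut, giving aldehyde **7** and the arylmagnesium reagent **10** (from bromide **9**, from phenol **8**). A cross-coupling at a CH2X group would need a separate device to tell the two geminal esters apart. Addition to the aldehyde does both jobs, since the new alkoxide can only reach the ester cis to it. The forward reaction needs aldehyde-over-ester selectivity and no enolisation at C4.

**7 from 5.** The formyl group is traced to a vinyl group (oxidative cleavage through diol **6**). The vinyl group is inert in the key step and is the natural C4 substituent of a π-allyl ring closure.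

**5 from 3 and 4.** O1–C2 and C3–C4 are cut. This turns a chiral trisubstituted heterocycle into a flat acceptor **3** and the racemic, commercial epoxide **4**. One catalytic step then forms the ring, two skeletal bonds and the controlling stereocentre C4, and every atom of both partners ends up in **5**. Cuts through C2–C3 or O1–C5 would leave a stereodefined acyclic chain to be made first. The forward reaction must fix C4 absolutely; C3 is not yet stereogenic, and C2 is correctable later.

**3 from 1 and 2.** The C=C bond is cut by a Knoevenagel transform to aldehyde **1** and malonate **2**, both commercial.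

## Roads not taken

**Alternative 1:** The cut runs through the bond between the arylmethyl carbon and C4 and through C2–C3. A butenolide supplies C3, C4, C5 and the acetoxymethyl carbon. In the forward sense the 2-lithio derivative of dithiane **A3** adds to menthyloxy butenolide **A2** anti to the acetal substituent, and the lactone enolate is trapped by aldehyde **1**. This gives the trans-disubstituted lactone **A1** as carbinol epimers. Desulfurisation, hydride reduction, acid-mediated closure of O1–C2, acetylation of the remaining primary hydroxyl and debenzylation would follow.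
- Merits: auxiliary control of this kind is very dependable, C3 and C4 are set in one operation, and the acetate question answers itself because ring closure uses up the other primary hydroxyl.
- Weak points: a stoichiometric auxiliary that must be pure at the acetal carbon, cryogenic organolithium chemistry, sulfur removal over Raney Ni beside benzyl ethers and a benzylic hydroxyl, and a late acid-mediated ring closure at a stage with two electron-rich benzylic positions.
- Comparison: in stereochemical reliability this road is at least equal to the chosen one and probably better, at a similar step count. The chosen plan offers a catalytic source of chirality, forms the oxolane in the key step instead of in a late ionising step, and needs no sulfur or auxiliary.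

**Alternative 2:** Both exocyclic carbon–ring bonds at C3 and C4 are traced to a two-carbon bridge across a C3=C4 double bond. An asymmetric Heck arylation of 2,3-dihydrofuran **A7** with aryl triflate **A8** would give dihydrofuran **A5**. Dichloroketene **A6**, made in situ by Zn dechlorination, would add across C3=C4 anti to the aryl group to give cyclobutanone **A4**. The four-membered ring would then be cut between its bridging carbons, and the end game would resemble the chosen one.
- Merits: C2 is set directly by a well-studied enantioselective reaction, and the cis relation at C3/C4 and their trans relation to the aryl group follow from ring fusion without equilibration.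
- Weak points: the Heck step must give the 2,5-dihydro isomer from an electron-rich triflate. The alkene of **A5** is unpolarised, so the ketene has no reason to place its carbonyl on C3 rather than C4. **A5** is a benzylic, allylic ether that zinc salts can ionise. Several extra operations are needed to turn the bridge into two different one-carbon groups.
- Comparison: this road sets C2 more securely than the chosen plan, which leaves C2 to the ring closure and to thermodynamics. The chosen plan has the two exocyclic carbons differentiated from the start, no regiochemical question, and fewer steps.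

**Alternative 3:** The cut is O1–C2 and C2–C3: C2 and its aryl group come from a carbene, the other four ring atoms and both side chains from an enal. A copper carbene from aryldiazomethane **A10** (CuOTf, chiral bisoxazoline) is attacked by the carbonyl oxygen of enal **A11**, and the vinyl carbonyl ylide closes by 6π electrocyclisation to dihydrofuran **A9**. Hydrogenation of the enol ether anti to the C3 substituent, desilylation, acetylation and debenzylation would follow.
- Merits: the whole skeleton with both aryl groups is assembled in one step, the shortest route on paper.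
- Weak points: an electron-rich, donor-only aryldiazomethane is unstable and prone to self-coupling. The ylide may close to a three-membered ring instead, or the carbene may cyclopropanate the alkene. Asymmetric induction requires the copper–ligand fragment to stay bound through the electrocyclisation. **A9** is an acid-labile enol ether that can aromatise. The aryl group on C2 contests the face selectivity of the hydrogenation.
- Comparison: in convergence and step count this road is clearly better. The chosen plan uses only well-used reaction types and rests its absolute configuration on a catalytic process with an understood stereochemical mechanism.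

Key step: step 2

Assumption: the sense of induction of the diphosphine in step 2 is not predicted here; (R)-BINAP is written and stands for whichever ligand enantiomer delivers (4R)-**5**.

## Route

Step 1
Reactants: 1 3,4-bis(benzyloxy)benzaldehyde; 2 dimethyl malonate
Product: 3 dimethyl 2-{[3,4-bis(benzyloxy)phenyl]methylidene}propanedioate
Conditions: piperidine (0.1 equiv), AcOH (0.1 equiv), toluene, reflux, Dean–Stark
Reagents that add atoms: none
Why: Knoevenagel condensation of a non-enolisable aryl aldehyde with a malonate, driven by azeotropic removal of water. No stereocentre forms, and the identical esters leave no alkene geometry to control.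

Step 2
Reactants: 3 dimethyl 2-{[3,4-bis(benzyloxy)phenyl]methylidene}propanedioate; 4 racemic 2-ethenyloxirane
Product: 5 dimethyl (2R,4R)-2-[3,4-bis(benzyloxy)phenyl]-4-ethenyloxolane-3,3-dicarboxylate (aryl and vinyl trans)
Conditions: Pd2(dba)3·CHCl3 (2.5 mol %), (R)-BINAP (6 mol %), THF, 40 °C, the epoxide added slowly by syringe pump
Reagents that add atoms: none
Why: Zerovalent palladium with the diphosphine opens racemic 4 by oxidative addition to a zwitterionic η3-allyl alkoxide of divalent palladium; the alkoxide adds reversibly to the β-carbon of 3 (oxa-Michael, O1–C2) and the malonate carbanion so formed attacks the internal allyl terminus anti to the metal (C3–C4), which returns the catalyst. The closest known reaction type is the palladium-catalysed formal (3+2) cycloaddition of vinyl epoxides with doubly activated alkenes, which is known in enantioselective form with chiral phosphine ligands. The oxolane closes by 5-exo allylic alkylation; attack at the distal allyl terminus would close a seven-membered ring and should not compete. C4 is set by the ligand: η3–η1–η3 interconversion equilibrates the allyl complexes from the two enantiomers of 4 faster than ring closure, so both enantiomers of the epoxide are funnelled through one allyl face in a dynamic kinetic asymmetric transformation. C2 is set in the same irreversible C–C bond formation, because the oxa-Michael adducts interconvert (Curtin–Hammett); the 2,4-trans arrangement is expected since it keeps the aryl group away from the metal–ligand unit in the envelope-like transition state, and it is the less secure of the two centres. The annulation joins one molecule of 4 to one of 3 with no co-product, so the partners are used in near-equimolar amounts, and slow addition of 4 keeps the zwitterion dilute against the full charge of 3 so that capture by the acceptor outruns self-reaction of the zwitterion. Enantiocontrol is needed at C4 only, since C3 is not yet stereogenic and C2 stays correctable at the stage of 14, where the aryl group of the wanted isomer lies on the convex face of the bicycle.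

Step 3
Reactants: 5 dimethyl (2R,4R)-2-[3,4-bis(benzyloxy)phenyl]-4-ethenyloxolane-3,3-dicarboxylate
Product: 7 dimethyl (2R,4R)-2-[3,4-bis(benzyloxy)phenyl]-4-formyloxolane-3,3-dicarboxylate, via 1,2-diol 6 (not isolated)
Conditions: OsO4 (2 mol %), NaIO4 (4 equiv), 2,6-lutidine (2 equiv), dioxane/H2O 3:1, rt
Reagents that add atoms: osmium tetroxide, O=[Os](=O)(=O)=O (delivers the oxygen); sodium periodate, [Na+].[O-]I(=O)(=O)=O (terminal oxidant that restores OsO4)
Why: Lemieux–Johnson oxidation: catalytic OsO4 dihydroxylates the monosubstituted alkene and periodate cleaves diol 6 in situ; it is preferred to ozone because the two dialkoxyarene rings are ozone-sensitive. C4 is not touched, and the aldehyde is used without chromatography to avoid enolisation at C4.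

Step 4
Reactants: 8 4-bromo-2-methoxyphenol
Product: 9 1-(benzyloxy)-4-bromo-2-methoxybenzene
Conditions: BnBr, K2CO3, DMF, 60 °C
Reagents that add atoms: benzyl bromide, BrCc1ccccc1
Why: Williamson ether synthesis on the phenoxide. The benzyl ether masks the acidic phenol for the organomagnesium step and is removed in the final hydrogenolysis.

Step 5
Reactants: 7 dimethyl (2R,4R)-2-[3,4-bis(benzyloxy)phenyl]-4-formyloxolane-3,3-dicarboxylate; 9 1-(benzyloxy)-4-bromo-2-methoxybenzene
Product: 12 methyl (3aR,6R,6aS)-6-[3,4-bis(benzyloxy)phenyl]-3-[4-(benzyloxy)-3-methoxyphenyl]-1-oxotetrahydro-1H,3H-furo[3,4-c]furan-6a-carboxylate (cis-fused lactone ester; both epimers at C3), via aryl Grignard reagent 10 (not isolated), via bromomagnesium alkoxide 11 (not isolated)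
Conditions: Mg turnings, THF, 40 °C (9 → 10, 1.15 equiv); then 7, THF, −78 °C → 0 °C; aq. NH4Cl
Reagents that add atoms: none
Why: Grignard addition followed by lactonisation: at −78 °C the aryl nucleophile adds to the aldehyde much faster than to the two hindered esters, and on warming alkoxide 11 acylates the only ester it can reach, the one cis to it on C3 (5-exo-trig), which makes C3 stereogenic with its lactone carbonyl cis to the C4 substituent. The carbinol centre forms without control, which does not matter because it becomes a methylene group in step 9; only a slight excess of 10 is used so that the lactone is not attacked.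

Step 6
Reactants: 12 methyl (3aR,6R,6aS)-6-[3,4-bis(benzyloxy)phenyl]-3-[4-(benzyloxy)-3-methoxyphenyl]-1-oxotetrahydro-1H,3H-furo[3,4-c]furan-6a-carboxylate
Product: 14 (3aR,6S,6aS)-6-[3,4-bis(benzyloxy)phenyl]-3-[4-(benzyloxy)-3-methoxyphenyl]tetrahydro-1H,3H-furo[3,4-c]furan-1-one (cis-fused lactone; aryl on the convex face; both epimers at C3), via lithium carboxylate 13 (not isolated)
Conditions: LiCl (3 equiv), H2O (2 equiv), DMSO, 140 °C
Reagents that add atoms: none
Why: Krapcho dealkoxycarbonylation: chloride demethylates the ester (SN2 at methyl), carboxylate 13 loses CO2 and water protonates the lactone enolate. Only the cis ring fusion is accessible, so the new C–H bond is cis to the C4 hydrogen; expulsion of the ring oxygen from the enolate would be the reverse of a 5-endo-trig closure and is stereoelectronically disfavoured.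

Step 7
Reactants: 14 (3aR,6S,6aS)-6-[3,4-bis(benzyloxy)phenyl]-3-[4-(benzyloxy)-3-methoxyphenyl]tetrahydro-1H,3H-furo[3,4-c]furan-1-one
Product: 15 [(2S,3R,4R)-2-[3,4-bis(benzyloxy)phenyl]-4-{[4-(benzyloxy)-3-methoxyphenyl](hydroxy)methyl}oxolan-3-yl]methanol (carbinol epimers)
Conditions: LiAlH4, THF, 0 °C → rt
Reagents that add atoms: none
Why: Hydride reduction of a lactone to the 1,4-diol. No bond to a stereocentre is broken, benzyl ethers are inert, and the low temperature limits enolisation at C3.

Step 8
Reactants: 15 [(2S,3R,4R)-2-[3,4-bis(benzyloxy)phenyl]-4-{[4-(benzyloxy)-3-methoxyphenyl](hydroxy)methyl}oxolan-3-yl]methanol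
Product: 16 [(2S,3R,4R)-4-{(acetyloxy)[4-(benzyloxy)-3-methoxyphenyl]methyl}-2-[3,4-bis(benzyloxy)phenyl]oxolan-3-yl]methyl acetate (epimers at the acetoxy-bearing side-chain carbon)
Conditions: Ac2O, pyridine, DMAP (cat.), CH2Cl2, rt
Reagents that add atoms: acetic anhydride, CC(=O)OC(C)=O
Why: DMAP-catalysed acylation of both hydroxyl groups. The primary acetate is the one the target keeps; the benzylic acetate turns the carbinol into a leaving group for hydrogenolysis.

Step 9
Reactants: 16 [(2S,3R,4R)-4-{(acetyloxy)[4-(benzyloxy)-3-methoxyphenyl]methyl}-2-[3,4-bis(benzyloxy)phenyl]oxolan-3-yl]methyl acetate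
Product: 17 [(2S,3R,4R)-2-(3,4-dihydroxyphenyl)-4-[(4-hydroxy-3-methoxyphenyl)methyl]oxolan-3-yl]methyl acetate
Conditions: H2 (1 atm), 10% Pd/C, EtOAc, rt, stopped after uptake of 4 equiv H2
Reagents that add atoms: none
Why: Catalytic hydrogenolysis cleaves the three aryl benzyl ethers and the benzylic C–OAc bond, the latter more readily once the para-phenol is free, while the primary acetate is inert. The ring C2–O1 bond is also benzylic but its leaving group is an alkoxide, far poorer than acetate, and a non-nucleophilic solvent prevents solvolysis. No stereocentre is affected.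

## Compound list

1 | 3,4-bis(benzyloxy)benzaldehyde | O=Cc1ccc(OCc2ccccc2)c(OCc2ccccc2)c1 | starting material
2 | dimethyl malonate | COC(=O)CC(=O)OC | starting material
3 | dimethyl 2-{[3,4-bis(benzyloxy)phenyl]methylidene}propanedioate | COC(=O)C(=Cc1ccc(OCc2ccccc2)c(OCc2ccccc2)c1)C(=O)OC | intermediate
4 | racemic 2-ethenyloxirane | C=CC1CO1 | starting material
5 | dimethyl (2R,4R)-2-[3,4-bis(benzyloxy)phenyl]-4-ethenyloxolane-3,3-dicarboxylate | C=C[C@H]1CO[C@H](c2ccc(OCc3ccccc3)c(OCc3ccccc3)c2)C1(C(=O)OC)C(=O)OC | intermediate
6 | dimethyl (2R,4R)-2-[3,4-bis(benzyloxy)phenyl]-4-(1,2-dihydroxyethyl)oxolane-3,3-dicarboxylate (carbinol epimers) | OCC(O)[C@H]1CO[C@H](c2ccc(OCc3ccccc3)c(OCc3ccccc3)c2)C1(C(=O)OC)C(=O)OC | intermediate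
7 | dimethyl (2R,4R)-2-[3,4-bis(benzyloxy)phenyl]-4-formyloxolane-3,3-dicarboxylate | O=C[C@H]1CO[C@H](c2ccc(OCc3ccccc3)c(OCc3ccccc3)c2)C1(C(=O)OC)C(=O)OC | intermediate
8 | 4-bromo-2-methoxyphenol | COc1cc(Br)ccc1O | starting material
9 | 1-(benzyloxy)-4-bromo-2-methoxybenzene | COc1cc(Br)ccc1OCc1ccccc1 | intermediate
10 | [4-(benzyloxy)-3-methoxyphenyl]magnesium bromide | COc1cc([Mg]Br)ccc1OCc1ccccc1 | intermediate
11 | bromomagnesium alkoxide of dimethyl (2R,4R)-2-[3,4-bis(benzyloxy)phenyl]-4-{[4-(benzyloxy)-3-methoxyphenyl](hydroxy)methyl}oxolane-3,3-dicarboxylate (carbinol epimers) | Br[Mg]OC(c1ccc(OCc2ccccc2)c(OC)c1)[C@H]1CO[C@H](c2ccc(OCc3ccccc3)c(OCc3ccccc3)c2)C1(C(=O)OC)C(=O)OC | intermediate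
12 | methyl (3aR,6R,6aS)-6-[3,4-bis(benzyloxy)phenyl]-3-[4-(benzyloxy)-3-methoxyphenyl]-1-oxotetrahydro-1H,3H-furo[3,4-c]furan-6a-carboxylate (both C3 epimers) | COC(=O)[C@@]12[C@@H](c3ccc(OCc4ccccc4)c(OCc4ccccc4)c3)OC[C@@H]1C(c1ccc(OCc3ccccc3)c(OC)c1)OC2=O | intermediate
13 | lithium (3aR,6R,6aS)-6-[3,4-bis(benzyloxy)phenyl]-3-[4-(benzyloxy)-3-methoxyphenyl]-1-oxotetrahydro-1H,3H-furo[3,4-c]furan-6a-carboxylate (both C3 epimers) | [Li+].[O-]C(=O)[C@@]12[C@@H](c3ccc(OCc4ccccc4)c(OCc4ccccc4)c3)OC[C@@H]1C(c1ccc(OCc3ccccc3)c(OC)c1)OC2=O | intermediate
14 | (3aR,6S,6aS)-6-[3,4-bis(benzyloxy)phenyl]-3-[4-(benzyloxy)-3-methoxyphenyl]tetrahydro-1H,3H-furo[3,4-c]furan-1-one (both C3 epimers) | O=C1OC(c2ccc(OCc3ccccc3)c(OC)c2)[C@H]2CO[C@H](c3ccc(OCc4ccccc4)c(OCc4ccccc4)c3)[C@@H]12 | intermediate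
15 | [(2S,3R,4R)-2-[3,4-bis(benzyloxy)phenyl]-4-{[4-(benzyloxy)-3-methoxyphenyl](hydroxy)methyl}oxolan-3-yl]methanol (carbinol epimers) | OC(c1ccc(OCc2ccccc2)c(OC)c1)[C@H]1CO[C@H](c2ccc(OCc3ccccc3)c(OCc3ccccc3)c2)[C@H]1CO | intermediate
16 | [(2S,3R,4R)-4-{(acetyloxy)[4-(benzyloxy)-3-methoxyphenyl]methyl}-2-[3,4-bis(benzyloxy)phenyl]oxolan-3-yl]methyl acetate (side-chain epimers) | CC(=O)OC(c1ccc(OCc2ccccc2)c(OC)c1)[C@H]1CO[C@H](c2ccc(OCc3ccccc3)c(OCc3ccccc3)c2)[C@H]1COC(C)=O | intermediate
17 | [(2S,3R,4R)-2-(3,4-dihydroxyphenyl)-4-[(4-hydroxy-3-methoxyphenyl)methyl]oxolan-3-yl]methyl acetate | COc1cc(C[C@H]2CO[C@H](c3ccc(O)c(O)c3)[C@H]2COC(C)=O)ccc1O | target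

## Step count and risks

Total step count: 9. Longest linear sequence: 8 steps (1 → 3 → 5 → 7 → 12 → 14 → 15 → 16 → 17, that is steps 1, 2, 3, 5, 6, 7, 8, 9); step 4 is a one-step branch.

**Step 2 (key step).** The most likely failure is a slow oxa-Michael addition, because the two alkoxy groups on the aryl ring lower the electrophilicity of **3**; the zwitterionic allyl alkoxide would then be consumed by oligomerisation or isomerisation even when **4** is added slowly. Incomplete facial discrimination at the allyl unit and poor control of C2 relative to C4 are the other dangers. The fallback changes the acceptor. Aldehyde **1** is condensed with Meldrum's acid to 5-{[3,4-bis(benzyloxy)phenyl]methylidene}-2,2-dimethyl-1,3-dioxane-4,6-dione F1, a far stronger acceptor of the kind most used in such annulations. Annulation of F1 with **4** under Pd2(dba)3 and the diphosphine would give the spiro adduct (1R,4R)-1-[3,4-bis(benzyloxy)phenyl]-4-ethenyl-8,8-dimethyl-2,7,9-trioxaspiro[4.5]decane-6,10-dione F2. NaOMe in MeOH would open the dioxanedione, with loss of acetone, to (2R,4R)-2-[3,4-bis(benzyloxy)phenyl]-4-ethenyl-3-(methoxycarbonyl)oxolane-3-carboxylic acid F3. MeI with K2CO3 in DMF would then give **5**. The fallback sets out from **1** and returns at **5**. The C2 configuration has a second safeguard in either case: it is a benzylic ether carbon, and in **14** the wanted isomer has the aryl group on the convex face, so acid-mediated reversible opening of C2–O1 at that stage should favour it.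

**Step 5.** The basic arylmagnesium reagent may enolise the α-branched aldehyde, which would erode the configuration at C4 or expel the ring oxygen. Competing addition to an ester or to the lactone, and incomplete lactonisation of one carbinol epimer, are lesser risks. The fallback replaces the organomagnesium reagent by a rhodium-catalysed 1,2-addition under near-neutral conditions. Bromide **9** would be converted (n-BuLi, then B(OiPr)3, then aqueous acid) to [4-(benzyloxy)-3-methoxyphenyl]boronic acid F4. Addition of F4 to **7** with Rh(acac)(CO)2 and dppf in aqueous DME would give dimethyl (2R,4R)-2-[3,4-bis(benzyloxy)phenyl]-4-{[4-(benzyloxy)-3-methoxyphenyl](hydroxy)methyl}oxolane-3,3-dicarboxylate F5. Catalytic DBU would close F5 to **12**. The fallback sets out from **7** and **9** and returns at **12**.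

**Step 6.** At 140 °C chloride may attack the electron-rich benzylic carbon of the lactone instead of the ester methyl group and open the lactone, or the transient enolate may expel the ring oxygen from C2. The fallback separates hydrolysis from decarboxylation. LiOH in aqueous THF would hydrolyse the ester (and reversibly the lactone) of **12**. Acidification would re-close the cis lactone to (3aR,6R,6aS)-6-[3,4-bis(benzyloxy)phenyl]-3-[4-(benzyloxy)-3-methoxyphenyl]-1-oxotetrahydro-1H,3H-furo[3,4-c]furan-6a-carboxylic acid F6. Warming F6 in toluene at about 100 °C would decarboxylate it to **14**. The fallback sets out from **12** and returns at **14**.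

**Step 9.** The danger is over-reduction: once the benzyl ethers have gone, the ring C2–O1 bond is para-hydroxybenzylic and may be hydrogenolysed during the time the benzylic acetate needs. Sluggish loss of that acetate is the converse risk. The fallback removes the benzylic oxygen by a radical path before any hydrogenolysis. From **15**, selective acetylation of the primary hydroxyl (Ac2O, 2,4,6-collidine, −20 °C) would give [(2S,3R,4R)-2-[3,4-bis(benzyloxy)phenyl]-4-{[4-(benzyloxy)-3-methoxyphenyl](hydroxy)methyl}oxolan-3-yl]methyl acetate F7. 1,1′-Thiocarbonyldiimidazole would convert it to [(2S,3R,4R)-2-[3,4-bis(benzyloxy)phenyl]-4-{[4-(benzyloxy)-3-methoxyphenyl][(1H-imidazole-1-carbothioyl)oxy]methyl}oxolan-3-yl]methyl acetate F8. Barton–McCombie reduction (Bu3SnH, AIBN, toluene, 90 °C) would give [(2S,3R,4R)-4-{[4-(benzyloxy)-3-methoxyphenyl]methyl}-2-[3,4-bis(benzyloxy)phenyl]oxolan-3-yl]methyl acetate F9. A brief hydrogenolysis (H2, 10% Pd/C, EtOAc) then has only aryl benzyl ethers to cleave and can be stopped early. The fallback sets out from **15** and returns at **17**.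

## Further compounds

F1 | step 2 | 5-{[3,4-bis(benzyloxy)phenyl]methylidene}-2,2-dimethyl-1,3-dioxane-4,6-dione | CC1(C)OC(=O)C(=Cc2ccc(OCc3ccccc3)c(OCc3ccccc3)c2)C(=O)O1
F2 | step 2 | (1R,4R)-1-[3,4-bis(benzyloxy)phenyl]-4-ethenyl-8,8-dimethyl-2,7,9-trioxaspiro[4.5]decane-6,10-dione | C=C[C@H]1CO[C@H](c2ccc(OCc3ccccc3)c(OCc3ccccc3)c2)C12C(=O)OC(C)(C)OC2=O
F3 | step 2 | (2R,4R)-2-[3,4-bis(benzyloxy)phenyl]-4-ethenyl-3-(methoxycarbonyl)oxolane-3-carboxylic acid (both C3 epimers) | C=C[C@H]1CO[C@H](c2ccc(OCc3ccccc3)c(OCc3ccccc3)c2)C1(C(=O)O)C(=O)OC
F4 | step 5 | [4-(benzyloxy)-3-methoxyphenyl]boronic acid | COc1cc(B(O)O)ccc1OCc1ccccc1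
F5 | step 5 | dimethyl (2R,4R)-2-[3,4-bis(benzyloxy)phenyl]-4-{[4-(benzyloxy)-3-methoxyphenyl](hydroxy)methyl}oxolane-3,3-dicarboxylate (carbinol epimers) | OC(c1ccc(OCc2ccccc2)c(OC)c1)[C@H]1CO[C@H](c2ccc(OCc3ccccc3)c(OCc3ccccc3)c2)C1(C(=O)OC)C(=O)OC
F6 | step 6 | (3aR,6R,6aS)-6-[3,4-bis(benzyloxy)phenyl]-3-[4-(benzyloxy)-3-methoxyphenyl]-1-oxotetrahydro-1H,3H-furo[3,4-c]furan-6a-carboxylic acid (both C3 epimers) | OC(=O)[C@@]12[C@@H](c3ccc(OCc4ccccc4)c(OCc4ccccc4)c3)OC[C@@H]1C(c1ccc(OCc3ccccc3)c(OC)c1)OC2=O
F7 | step 9 | [(2S,3R,4R)-2-[3,4-bis(benzyloxy)phenyl]-4-{[4-(benzyloxy)-3-methoxyphenyl](hydroxy)methyl}oxolan-3-yl]methyl acetate (carbinol epimers) | OC(c1ccc(OCc2ccccc2)c(OC)c1)[C@H]1CO[C@H](c2ccc(OCc3ccccc3)c(OCc3ccccc3)c2)[C@H]1COC(C)=O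
F8 | step 9 | [(2S,3R,4R)-2-[3,4-bis(benzyloxy)phenyl]-4-{[4-(benzyloxy)-3-methoxyphenyl][(1H-imidazole-1-carbothioyl)oxy]methyl}oxolan-3-yl]methyl acetate (side-chain epimers) | S=C(OC(c1ccc(OCc2ccccc2)c(OC)c1)[C@H]1CO[C@H](c2ccc(OCc3ccccc3)c(OCc3ccccc3)c2)[C@H]1COC(C)=O)n1ccnc1
F9 | step 9 | [(2S,3R,4R)-4-{[4-(benzyloxy)-3-methoxyphenyl]methyl}-2-[3,4-bis(benzyloxy)phenyl]oxolan-3-yl]methyl acetate | COc1cc(C[C@H]2CO[C@H](c3ccc(OCc4ccccc4)c(OCc4ccccc4)c3)[C@H]2COC(C)=O)ccc1OCc1ccccc1
A1 | alternative 1 | (5R)-3-{[3,4-bis(benzyloxy)phenyl](hydroxy)methyl}-4-{2-[4-(benzyloxy)-3-methoxyphenyl]-1,3-dithian-2-yl}-5-[(1R,2S,5R)-menthyloxy]oxolan-2-one, 3,4-trans and 4,5-trans, carbinol epimers | CC(C)[C@@H]1CC[C@@H](C)C[C@H]1O[C@@H]2OC(=O)[C@H](C(O)c4ccc(OCc5ccccc5)c(OCc5ccccc5)c4)[C@H]2C3(c4ccc(OCc5ccccc5)c(OC)c4)SCCCS3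
A2 | alternative 1 | (5R)-5-[(1R,2S,5R)-menthyloxy]furan-2(5H)-one | CC(C)[C@@H]1CC[C@@H](C)C[C@H]1O[C@@H]1OC(=O)C=C1
A3 | alternative 1 | 2-[4-(benzyloxy)-3-methoxyphenyl]-1,3-dithiane | COc1cc(C2SCCCS2)ccc1OCc1ccccc1
A4 | alternative 2 | cis-fused 2-[3,4-bis(benzyloxy)phenyl]-6,6-dichloro-3-oxabicyclo[3.2.0]heptan-7-one, aryl anti to the four-membered ring | O=C1[C@@H]2[C@@H](c3ccc(OCc4ccccc4)c(OCc4ccccc4)c3)OC[C@@H]2C1(Cl)Cl
A5 | alternative 2 | (2S)-2-[3,4-bis(benzyloxy)phenyl]-2,5-dihydrofuran | C1=C[C@@H](c2ccc(OCc3ccccc3)c(OCc3ccccc3)c2)OC1
A6 | alternative 2 | dichloroketene | ClC(Cl)=C=O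
A7 | alternative 2 | 2,3-dihydrofuran | C1CC=CO1
A8 | alternative 2 | 3,4-bis(benzyloxy)phenyl trifluoromethanesulfonate | O=S(=O)(Oc1ccc(OCc2ccccc2)c(OCc2ccccc2)c1)C(F)(F)F
A9 | alternative 3 | (2S,3R)-2-[3,4-bis(benzyloxy)phenyl]-4-{[4-(benzyloxy)-3-methoxyphenyl]methyl}-3-{[(tert-butyldimethylsilyl)oxy]methyl}-2,3-dihydrofuran | COc1cc(CC2=CO[C@H](c3ccc(OCc4ccccc4)c(OCc4ccccc4)c3)[C@H]2CO[Si](C)(C)C(C)(C)C)ccc1OCc1ccccc1
A10 | alternative 3 | [3,4-bis(benzyloxy)phenyl]diazomethane | [N-]=[N+]=Cc1ccc(OCc2ccccc2)c(OCc2ccccc2)c1
A11 | alternative 3 | (E)-2-{[4-(benzyloxy)-3-methoxyphenyl]methyl}-4-[(tert-butyldimethylsilyl)oxy]but-2-enal | O=C/C(Cc1ccc(OCc2ccccc2)c(OC)c1)=C/CO[Si](C)(C)C(C)(C)C
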